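## Retrosynthetic overview

- **Carbocycle numbering:** C1 = carbinol carbon, C2 = CH2, C3 = CHBr, C4 = C(CH3)Cl. The C4–Cl bond and the free C1–OH come last, from BCl3 opening of a temporary C1–O–C4 bridge. That bridge comes from NBS bromoetherification of a 1-substituted 4-methylcyclohex-3-en-1-ol.
- **Enabling feature:** the tertiary C1–O bond is homoallylic (C1–C2–C3=C4) to the alkene hidden under the Br/Cl pair. Reconnecting C1–C3 gives a thujane-type bicyclo[3.1.0]hexane, with C1, C3, C4, C5 and C6 as the cyclopentane and C2 as the cyclopropane CH2. MeLi and then H3O+ on its C4 ketone enlarges the ring from five to six members.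
- **Oxane:** it is closed on the bicyclic ketone by 6-endo bromoetherification of a prenyl chain by the tertiary OH.
- **Fragment union:** a bridgehead cyclopropyl Grignard reagent (from cyclopentane-1,3-dione via CBS reduction and Simmons–Smith) adds under chelation control to (R)-3-benzyloxy-sulcatone. The eight carbons of sulcatone become the whole oxane part.
- **Ring order:** cyclopentene (purchased ring) → cyclopropane → oxane → cyclohexene (by enlargement) → oxa-bridge (temporary, opened at the end).

Key step: step 9

Assumption: the carbinol centre of 14 is lost in the same flask. It is drawn for methyl attack anti to the cyclopropane CH2, and its configuration does not matter.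

## Route

Step 1
Reactants: 1 cyclopentane-1,3-dione
Product: 2 3-iodocyclopent-2-en-1-one
Conditions: PPh3, I2, Et3N, MeCN, rt → reflux
Reagents that add atoms: iodine, II
Why: Ph3P·I2 activates the enol oxygen of the 1,3-diketone and iodide adds and eliminates (β-diketone to β-halo enone conversion), with no stereocenter formed.

Step 2
Reactants: 2 3-iodocyclopent-2-en-1-one
Product: 3 (S)-3-iodocyclopent-2-en-1-ol
Conditions: (R)-Me-CBS (10 mol %), BH3·SMe2, THF, −20 °C; aq. work-up
Reagents that add atoms: none
Why: Corey–Bakshi–Shibata reduction, in which the iodoalkenyl arm acts as the large group, so the (R)-oxazaborolidine should give the (S)-allylic alcohol as the relay stereocenter of the ring fragment.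

Step 3
Reactants: 3 (S)-3-iodocyclopent-2-en-1-ol
Product: 4 (1S,2S,5R)-5-iodobicyclo[3.1.0]hexan-2-ol (OH cis to the cyclopropane CH2)
Conditions: Et2Zn, CH2I2, CH2Cl2, −10 °C → rt; aq. work-up
Reagents that add atoms: diiodomethane, ICI
Why: Hydroxyl-directed Simmons–Smith cyclopropanation, a reaction type known for β-iodo allylic alcohols, in which the zinc alkoxide delivers CH2 to the face syn to OH and so sets both bridgehead centers.

Step 4
Reactants: 5 6-methylhept-5-en-2-one (sulcatone)
Product: 7 (R)-3-hydroxy-6-methylhept-5-en-2-one, via aminoxy ketone 6 (not isolated)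
Conditions: PhNO (slow addition), L-proline (20 mol %), excess 5, DMSO, rt; then CuSO4·5H2O (30 mol %), MeOH, 0 °C
Reagents that add atoms: nitrosobenzene, O=Nc1ccccc1
Why: Proline-catalysed enamine α-aminoxylation at the more substituted (methylene) enamine is followed by Cu(II)-catalysed N–O cleavage, and the carboxylic acid of L-proline steers the electrophile to one enamine face to give the (R)-ketol.

Step 5
Reactants: 7 (R)-3-hydroxy-6-methylhept-5-en-2-one
Product: 8 (R)-3-(benzyloxy)-6-methylhept-5-en-2-one
Conditions: BnOC(=NH)CCl3, TfOH (cat.), CH2Cl2/cyclohexane, 0 °C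
Reagents that add atoms: benzyl 2,2,2-trichloroacetimidate, ClC(Cl)(Cl)C(=N)OCc1ccccc1
Why: Acid-catalysed imidate benzylation avoids base, so the enolisable ketol center is not epimerised, and it installs an ether that can chelate magnesium.

Step 6
Reactants: 4 (1S,2S,5R)-5-iodobicyclo[3.1.0]hexan-2-ol; 8 (R)-3-(benzyloxy)-6-methylhept-5-en-2-one
Product: 11 (1R,2S,5R)-5-[(2R,3R)-3-(benzyloxy)-2-hydroxy-6-methylhept-5-en-2-yl]bicyclo[3.1.0]hexan-2-ol, via dilithio species 9 (not isolated), via bis(bromomagnesio) species 10 (not isolated)
Conditions: 4, t-BuLi (3.1 equiv), Et2O, −78 °C; MgBr2·OEt2 (2.2 equiv), −78 → 0 °C; 8, THF, −78 °C; aq. work-up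
Reagents that add atoms: none
Why: Iodine–lithium exchange at the bridgehead cyclopropyl carbon is configurationally locked, and the derived Grignard reagent attacks the five-membered Mg chelate of the α-benzyloxy ketone from the side of the α-H (Cram chelate model), which sets the tertiary carbinol center relative to the benzyloxy center.

Step 7
Reactants: 11 the diol of step 6
Product: 12 (1R,5R)-5-[(2R,3R)-3-(benzyloxy)-2-hydroxy-6-methylhept-5-en-2-yl]bicyclo[3.1.0]hexan-2-one
Conditions: TPAP (5 mol %), NMO, 4 Å MS, CH2Cl2, rt
Reagents that add atoms: none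
Why: Ley–Griffith oxidation touches only the secondary cyclopropyl carbinol, while the tertiary alcohol, the alkene and the benzyl ether are inert under these neutral conditions.

Step 8
Reactants: 12 the hydroxy ketone of step 7
Product: 13 (1R,5R)-5-[(2R,3R,5R)-3-(benzyloxy)-5-bromo-2,6,6-trimethyloxan-2-yl]bicyclo[3.1.0]hexan-2-one
Conditions: NBS (1.1 equiv), (CF3)2CHOH, 4 Å MS, 0 °C, dark
Reagents that add atoms: N-bromosuccinimide, O=C1CCC(=O)N1Br
Why: Bromonium-induced 6-endo (Markovnikov) bromoetherification by the only free OH in an ionising solvent, through a chair transition state with the quaternary bicyclic group equatorial and CH3 axial, which places Br equatorial and sets the C–Br center.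

Step 9
Reactants: 13 the bromo-oxanyl cyclopropyl ketone of step 8
Product: 15 (1R)-1-[(2S,3R,5R)-3-(benzyloxy)-5-bromo-2,6,6-trimethyloxan-2-yl]-4-methylcyclohex-3-en-1-ol, via tertiary cyclopropylcarbinol 14 (not isolated)
Conditions: MeLi (1.3 equiv), Et2O/THF, −78 °C; then 1 M aq. H2SO4/THF, 0 °C → rt
Reagents that add atoms: methyllithium, [Li]C; water, O
Why: MeLi adds 1,2 to the cyclopropyl ketone and, on acidification, carbinol 14 ionises to a bisected tertiary cyclopropylcarbinyl cation in which the zero-bridge bond C1–C5 of the bicyclo[3.1.0]hexane breaks while water binds to C5, so that the cyclopentane (C1–C5) takes up the cyclopropane CH2 (C6) and becomes the cyclohexene. The closest known reaction type is the acid-catalysed cyclopropylcarbinyl–homoallyl rearrangement of thujane-type carbinols to p-menth-1-en-4-ols (sabinene hydrate to terpinen-4-ol). No ring is closed by a new ring bond: the six-membered ring arises by scission of the bond shared by the three- and five-membered rings, and the only new bond is the exocyclic C5–OH. The new tertiary carbinol center is controlled by the cyclopropane configuration set in step 3, because water must enter anti to the breaking C1–C5 bond (inversion at C5), whereas the carbinol center of 14 is destroyed and its epimer ratio is irrelevant. The step needs cleavage of the internal and not the external cyclopropane bond, which is secured by charge build-up at the fully substituted C5 instead of the primary C6, and this also fixes the alkene between the former C1 and C2, exactly where Br and Cl are needed. The competing 1,2-shift from the neighbouring oxane carbon and proton loss are held back by a water-rich medium, low temperature and the two β-oxygen atoms, which make the opening nucleophile-assisted rather than a free-cation process.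

Step 10
Reactants: 15 the cyclohexenol of step 9
Product: 16 (2S,3R,5R)-3-(benzyloxy)-5-bromo-2-[(1S,2S,4R)-2-bromo-1-methyl-7-oxabicyclo[2.2.1]heptan-4-yl]-2,6,6-trimethyloxane (ring Br endo, anti to the oxygen bridge)
Conditions: NBS (1.1 equiv), CH2Cl2, 0 °C, dark
Reagents that add atoms: N-bromosuccinimide, O=C1CCC(=O)N1Br
Why: Intramolecular 5-exo Markovnikov bromoetherification (the halocyclisation of cyclohex-3-enols to 7-oxabicyclo[2.2.1]heptanes), in which only the reversibly formed bromonium ion on the face opposite to the axial tertiary OH can be captured, so Br ends cis to the oxane substituent and the new C–O bond marks the face that chlorine must occupy.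

Step 11
Reactants: 16 the bromo oxa-bridged compound of step 10
Product: 17 (2S,3R,5R)-5-bromo-2-[(1R,3S,4S)-3-bromo-4-chloro-1-hydroxy-4-methylcyclohexyl]-2,6,6-trimethyloxan-3-ol (target)
Conditions: BCl3 (4 equiv), CH2Cl2, −78 → −30 °C; then H2O
Reagents that add atoms: boron trichloride, ClB(Cl)Cl
Why: Boron trichloride ether cleavage, in which the tied-back strained bridge oxygen binds BCl3 in preference to the shielded oxane oxygen, the endo bromine anti to the C(CH3)–O bond assists ionisation to the bromonium ion, and chloride from the borate opens it at the tertiary carbon on the face the oxygen left (double inversion, net retention), which gives the trans-diequatorial bromochloride that a direct diaxial BrCl addition (Fürst–Plattner) would not give, while the benzyl ether is cleaved in the same flask.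

## Compound list

1 | cyclopentane-1,3-dione | O=C1CCC(=O)C1 | starting material
2 | 3-iodocyclopent-2-en-1-one | O=C1CCC(I)=C1 | intermediate
3 | (S)-3-iodocyclopent-2-en-1-ol | O[C@H]1CCC(I)=C1 | intermediate
4 | (1S,2S,5R)-5-iodobicyclo[3.1.0]hexan-2-ol | O[C@H]1CC[C@@]2(I)C[C@@H]12 | intermediate
5 | 6-methylhept-5-en-2-one (sulcatone) | CC(=O)CCC=C(C)C | starting material
6 | (R)-6-methyl-3-[(phenylamino)oxy]hept-5-en-2-one | CC(=O)[C@H](ONc1ccccc1)CC=C(C)C | intermediate
7 | (R)-3-hydroxy-6-methylhept-5-en-2-one | CC(=O)[C@H](O)CC=C(C)C | intermediate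
8 | (R)-3-(benzyloxy)-6-methylhept-5-en-2-one | CC(=O)[C@H](OCc1ccccc1)CC=C(C)C | intermediate
9 | O,C5-dilithio derivative of 4 (configuration retained) | [Li]O[C@H]1CC[C@@]2([Li])C[C@@H]12 | intermediate
10 | O,C5-bis(bromomagnesio) derivative of 4 (configuration retained) | Br[Mg]O[C@H]1CC[C@@]2([Mg]Br)C[C@@H]12 | intermediate
11 | (1R,2S,5R)-5-[(2R,3R)-3-(benzyloxy)-2-hydroxy-6-methylhept-5-en-2-yl]bicyclo[3.1.0]hexan-2-ol | C[C@](O)([C@H](OCc3ccccc3)CC=C(C)C)[C@@]12CC[C@H](O)[C@@H]1C2 | intermediate
12 | (1R,5R)-5-[(2R,3R)-3-(benzyloxy)-2-hydroxy-6-methylhept-5-en-2-yl]bicyclo[3.1.0]hexan-2-one | C[C@](O)([C@H](OCc3ccccc3)CC=C(C)C)[C@@]12CCC(=O)[C@@H]1C2 | intermediate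
13 | (1R,5R)-5-[(2R,3R,5R)-3-(benzyloxy)-5-bromo-2,6,6-trimethyloxan-2-yl]bicyclo[3.1.0]hexan-2-one | CC1(C)O[C@](C)([C@@]23CCC(=O)[C@@H]2C3)[C@H](OCc4ccccc4)C[C@H]1Br | intermediate
14 | (1R,2S,5R)-5-[(2R,3R,5R)-3-(benzyloxy)-5-bromo-2,6,6-trimethyloxan-2-yl]-2-methylbicyclo[3.1.0]hexan-2-ol | CC1(C)O[C@](C)([C@@]23CC[C@](C)(O)[C@@H]2C3)[C@H](OCc4ccccc4)C[C@H]1Br | intermediate
15 | (1R)-1-[(2S,3R,5R)-3-(benzyloxy)-5-bromo-2,6,6-trimethyloxan-2-yl]-4-methylcyclohex-3-en-1-ol | CC1(C)O[C@](C)([C@@]2(O)CCC(C)=CC2)[C@H](OCc3ccccc3)C[C@H]1Br | intermediate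
16 | (2S,3R,5R)-3-(benzyloxy)-5-bromo-2-[(1S,2S,4R)-2-bromo-1-methyl-7-oxabicyclo[2.2.1]heptan-4-yl]-2,6,6-trimethyloxane | CC1(C)O[C@](C)([C@@]23CC[C@](C)(O3)[C@@H](Br)C2)[C@H](OCc4ccccc4)C[C@H]1Br | intermediate
17 | (2S,3R,5R)-5-bromo-2-[(1R,3S,4S)-3-bromo-4-chloro-1-hydroxy-4-methylcyclohexyl]-2,6,6-trimethyloxan-3-ol | CC1(C)O[C@](C)([C@@]2(O)CC[C@](C)(Cl)[C@@H](Br)C2)[C@H](O)C[C@H]1Br | target

## Step count and weak points

Total step count: 11. Longest linear sequence: 9 (steps 1–3 and 6–11).

**Step 9.**
- **Risk:** as charge builds up at the quaternary cyclopropane carbon, a pinacol-type 1,2-shift from the neighbouring oxane carbon may outrun capture by water. Proton loss to dienes may do the same, and a looser ion pair would erode the inversion.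
- **Fallback idea:** the ring enlargement is moved ahead of the oxane closure and is ended by an internal nucleophile on an acylated oxygen, which cannot support the shift.
- **Fallback path:**
  - It sets out from 12. Trichloroacetyl isocyanate (CH2Cl2, 0 °C) should give the N-trichloroacetyl carbamate F1.
  - K2CO3/MeOH should then give the primary carbamate F2.
  - Excess MeLi (−78 °C) should give the tertiary cyclopropylcarbinol F3.
  - PPTS in wet MeCN ionises the carbinol. The carbamate carbonyl oxygen takes the quaternary carbon 5-exo from the backside to give the iminocarbonate F4.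
  - This is hydrolysed in the same flask to the spiro cyclic carbonate F5.
  - K2CO3/MeOH frees the diol F6.
  - Two equivalents of NBS in HFIP close first the oxane and then the oxa-bridge. The fallback comes back to the route at 16.

**Step 11.**
- **Risk:** BCl3 may also ionise a C–O bond of the oxane (ring loss). The bridge may ionise at the wrong bridgehead, or proton loss may replace chloride capture.
- **Fallback idea:** ether cleavage is avoided altogether.
- **Fallback path:**
  - It sets out from 15, which is treated with NBS and ClTi(OiPr)3 (hexanes/CH2Cl2, −20 °C).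
  - This is a hydroxyl-directed bromochlorination. The titanium alkoxide of the axial OH delivers chloride to its own face of the bromonium ion and should give the O-benzyl ether of the target F7.
  - Visible-light DDQ debenzylation (wet CH2Cl2) comes back to the route at 17.

**Step 8.**
- **Risk:** 5-exo closure to an oxolane may compete with the 6-endo mode, and facial selectivity at the bromonium stage may be poor.
- **Fallback idea:** a reversible mercury(II) cyclisation is used under thermodynamic control.
- **Fallback path:**
  - It sets out from 12. Hg(OCOCF3)2 in MeNO2 followed by aq. KBr should give the equatorial oxanyl mercury bromide F8.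
  - Bromodemercuration with Br2 in pyridine (retention) comes back to the route at 13.

## Further compounds

F1 | step 9 | N-(trichloroacetyl)carbamate of the tertiary alcohol of 12 (configuration as in 12) | C[C@](OC(=O)NC(=O)C(Cl)(Cl)Cl)([C@H](OCc3ccccc3)CC=C(C)C)[C@@]12CCC(=O)[C@@H]1C2
F2 | step 9 | primary carbamate of the tertiary alcohol of 12 (configuration as in 12) | C[C@](OC(N)=O)([C@H](OCc3ccccc3)CC=C(C)C)[C@@]12CCC(=O)[C@@H]1C2
F3 | step 9 | tertiary cyclopropylcarbinol from F2 and MeLi (2-methylbicyclo[3.1.0]hexan-2-ol, carbinol center inconsequential) | C[C@](OC(N)=O)([C@H](OCc3ccccc3)CC=C(C)C)[C@@]12CC[C@](C)(O)[C@@H]1C2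
F4 | step 9 | spiro 2-imino-1,3-dioxolane (iminocarbonate) bridging the two tertiary oxygens of F6 | C[C@@]1([C@H](OCc3ccccc3)CC=C(C)C)OC(=N)O[C@@]12CCC(C)=CC2
F5 | step 9 | spiro cyclic carbonate of diol F6 | C[C@@]1([C@H](OCc3ccccc3)CC=C(C)C)OC(=O)O[C@@]12CCC(C)=CC2
F6 | step 9 | (1R)-1-[(2S,3R)-3-(benzyloxy)-2-hydroxy-6-methylhept-5-en-2-yl]-4-methylcyclohex-3-en-1-ol | C[C@](O)([C@H](OCc3ccccc3)CC=C(C)C)[C@@]1(O)CCC(C)=CC1
F7 | step 11 | 3-O-benzyl ether of 17 | CC1(C)O[C@](C)([C@@]2(O)CC[C@](C)(Cl)[C@@H](Br)C2)[C@H](OCc3ccccc3)C[C@H]1Br
F8 | step 8 | analogue of 13 with equatorial HgBr in place of the oxane bromine | CC1(C)O[C@](C)([C@@]23CCC(=O)[C@@H]2C3)[C@H](OCc4ccccc4)C[C@H]1[Hg]Br
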